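**Retrosynthetic overview**

1. Last disconnections: the three MOM ethers (O5, O7, O4'), then the C3–C1' bond between ring C and ring B (Suzuki–Miyaura coupling of 3-iodochromone 16 with chromenylboronate 9).
2. Ring D (the dimethylpyran on ring B) is disconnected in one operation at the C3'–CH= bond and the O2'–CMe2 bond, giving bromophenol 4 and prenal. Forward: boron-templated ortho attack on the aldehyde carbon, o-quinone methide, oxa-6π electrocyclization.
3. Enabling feature: in ring B, C3' lies between O2' and O4'. With O4' capped as a MOM ether and the other ortho carbon of the O2' phenol (the future C1') carrying Br, C3' is the only free carbon ortho to the only free phenol, so ring D can only fuse at O2'/C3'. The Br then becomes the handle for the C3–C1' bond.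
4. Rings A/C: phloroacetophenone is C-prenylated twice (the future C6 and C8), then ring C is closed by enaminone formation and iodocyclization.
5. Order of ring formation: ring B (bought), ring D (step 4); ring A (bought), ring C (step 9); union of the two bicycles (step 10); deprotection (step 11).

Key step: step 4

Remark: Kanzonol L has no stereocentre and no stereogenic double bond, so no step has to control configuration; isoflavone locants are used (rings A and C unprimed, ring B primed).

**Route**

Step 1
Reactants: 1 3-hydroxyphenyl benzoate (resorcinol monobenzoate)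
Product: 2 2-bromo-5-hydroxyphenyl benzoate
Conditions: NBS (1.0 equiv), MeCN, −20 °C → 0 °C
Reagents that add atoms: N-bromosuccinimide, O=C1CCC(=O)N1Br
Why: Electrophilic aromatic bromination in which the free hydroxyl is by far the stronger director, so bromine should enter para to it, at the carbon ortho to the weakly donating benzoate.

Step 2
Reactants: 2 2-bromo-5-hydroxyphenyl benzoate
Product: 3 2-bromo-5-(methoxymethoxy)phenyl benzoate
Conditions: MOMCl (1.3 equiv), iPr2NEt (1.5 equiv), CH2Cl2, 0 °C → rt
Reagents that add atoms: chloromethyl methyl ether (MOMCl), COCCl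
Why: Williamson-type O-alkylation (MOM ether formation) of the only free phenol, with the meta benzoate unable to migrate and stable to amine base.

Step 3
Reactants: 3 2-bromo-5-(methoxymethoxy)phenyl benzoate
Product: 4 2-bromo-5-(methoxymethoxy)phenol
Conditions: pyrrolidine (2 equiv), THF, rt; aq NH4Cl wash
Reagents that add atoms: none
Why: Aminolysis of the aryl ester (acyl transfer to the amine) frees the phenol ortho to bromine under conditions that leave the MOM acetal and the aryl bromide untouched.

Step 4
Reactants: 4 2-bromo-5-(methoxymethoxy)phenol; 5 3-methylbut-2-enal (prenal)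
Product: 8 8-bromo-5-(methoxymethoxy)-2,2-dimethyl-2H-chromene, via benzodioxaborinine 6 (not isolated), via o-quinone methide 7 (not isolated)
Conditions: 5 (2 equiv), PhB(OH)2 (1.0 equiv, recovered), EtCO2H (0.3 equiv), toluene, reflux, Dean–Stark trap
Reagents that add atoms: none
Why: Phenylboronic acid condenses with the phenolic O–H of 4 and with the aldehyde so that the aldehyde carbon of prenal is delivered within a six-membered boronate transition state to the only free ortho carbon (the future C3'), which forms the aryl–CH bond and gives the temporary ring of benzodioxaborinine 6; at reflux 6 loses PhB=O by cycloreversion to the vinylogous o-quinone methide 7, whose 1-oxatriene closes by thermal disrotatory oxa-6π electrocyclization, forming the O–CMe2 bond of ring D and restoring the aromaticity of ring B. The closest known reaction type is the phenylboronic acid-mediated condensation of phenols with α,β-unsaturated aldehydes to 2H-chromenes, a relative of the amine-promoted chromenylation of resorcinols. Ring D is the only ring closed, and it closes in a pericyclic 6π mode (formally 6-endo) and not by ionic O-alkylation, so chroman or reverse-prenyl by-products of conjugate addition are not expected. No stereocentre results, because the carbinol carbon of 6 is racemic and becomes trigonal in 7 and the new quaternary carbon carries two methyl groups. The step needs regioselectivity (C3' against C5' for the carbon–carbon bond, O2' against O4' for the oxygen–carbon bond) and 1,2- over 1,4-addition to the enal: bromine on the second ortho carbon and the MOM cap on O4' leave a single ortho C–H next to a single free phenol, and the boron tether enforces 1,2-attack there. The aryl bromide, the MOM acetal and the product alkene should tolerate catalytic propionic acid in refluxing toluene.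

Step 5
Reactants: 8 8-bromo-5-(methoxymethoxy)-2,2-dimethyl-2H-chromene
Product: 9 2-[5-(methoxymethoxy)-2,2-dimethyl-2H-chromen-8-yl]-4,4,5,5-tetramethyl-1,3,2-dioxaborolane
Conditions: B2pin2 (1.3 equiv), PdCl2(dppf) (5 mol %; dppf = 1,1'-bis(diphenylphosphino)ferrocene), KOAc (3 equiv), 1,4-dioxane, 90 °C
Reagents that add atoms: bis(pinacolato)diboron, CC1(C)OB(OC1(C)C)B1OC(C)(C)C(C)(C)O1
Why: Miyaura borylation of the aryl bromide under acetate base tolerates the acetal and the chromene alkene and turns the blocking bromine into the coupling handle.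

Step 6
Reactants: 10 1-(2,4,6-trihydroxyphenyl)ethan-1-one (phloroacetophenone); 11 1-bromo-3-methylbut-2-ene (prenyl bromide)
Product: 12 1-[2,4,6-trihydroxy-3,5-bis(3-methylbut-2-en-1-yl)phenyl]ethan-1-one
Conditions: 11 (2.1 equiv), KOH (10 % aq, 2.2 equiv), 0 °C → rt; acidify
Reagents that add atoms: none
Why: Double C-alkylation of the ambident phloroglucinol phenoxide, for which water as solvent favours carbon over oxygen attack, should place one prenyl group on each of the two equivalent ring carbons.

Step 7
Reactants: 12 1-[2,4,6-trihydroxy-3,5-bis(3-methylbut-2-en-1-yl)phenyl]ethan-1-one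
Product: 13 1-[2-hydroxy-4,6-bis(methoxymethoxy)-3,5-bis(3-methylbut-2-en-1-yl)phenyl]ethan-1-one
Conditions: MOMCl (2.4 equiv), iPr2NEt (3 equiv), CH2Cl2, 0 °C → rt
Reagents that add atoms: chloromethyl methyl ether (MOMCl), COCCl
Why: MOM ether formation on the para hydroxyl and on one of the two equivalent ortho hydroxyls, the last hydroxyl staying free because it is locked in a hydrogen bond to the acetyl carbonyl.

Step 8
Reactants: 13 1-[2-hydroxy-4,6-bis(methoxymethoxy)-3,5-bis(3-methylbut-2-en-1-yl)phenyl]ethan-1-one
Product: 14 (E)-3-(dimethylamino)-1-[2-hydroxy-4,6-bis(methoxymethoxy)-3,5-bis(3-methylbut-2-en-1-yl)phenyl]prop-2-en-1-one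
Conditions: DMF dimethyl acetal (3 equiv), toluene, 90 °C
Reagents that add atoms: N,N-dimethylformamide dimethyl acetal, COC(OC)N(C)C
Why: Condensation of the methyl ketone with the formamide acetal gives the push–pull enaminone in its thermodynamic E geometry, and the chelated phenol is not expected to be methylated.

Step 9
Reactants: 14 (E)-3-(dimethylamino)-1-[2-hydroxy-4,6-bis(methoxymethoxy)-3,5-bis(3-methylbut-2-en-1-yl)phenyl]prop-2-en-1-one
Product: 16 3-iodo-5,7-bis(methoxymethoxy)-6,8-bis(3-methylbut-2-en-1-yl)-4H-chromen-4-one, via aminochromanone 15 (not isolated)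
Conditions: I2 (1.1 equiv), pyridine (1.5 equiv), CHCl3, 0 °C → rt; aq Na2S2O3
Reagents that add atoms: iodine, II
Why: Iodine-mediated cyclization of an o-hydroxyaryl enaminone (α-iodination, 6-endo attack of the phenol on the iminium carbon to give 15, loss of dimethylamine), in which the enaminone should far outpace the trisubstituted prenyl alkenes as nucleophile while pyridine buffers the acid.

Step 10
Reactants: 16 3-iodo-5,7-bis(methoxymethoxy)-6,8-bis(3-methylbut-2-en-1-yl)-4H-chromen-4-one; 9 2-[5-(methoxymethoxy)-2,2-dimethyl-2H-chromen-8-yl]-4,4,5,5-tetramethyl-1,3,2-dioxaborolane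
Product: 17 5,7-bis(methoxymethoxy)-3-[5-(methoxymethoxy)-2,2-dimethyl-2H-chromen-8-yl]-6,8-bis(3-methylbut-2-en-1-yl)-4H-chromen-4-one
Conditions: PdCl2(dppf) (5 mol %), Na2CO3 (2 M aq, 3 equiv), DME, 80 °C
Reagents that add atoms: none
Why: Suzuki–Miyaura coupling of a 3-iodochromone with an arylboronate is the standard construction of the isoflavone C3–C1' bond, and the mild carbonate base limits ring-opening of the chromone.

Step 11
Reactants: 17 5,7-bis(methoxymethoxy)-3-[5-(methoxymethoxy)-2,2-dimethyl-2H-chromen-8-yl]-6,8-bis(3-methylbut-2-en-1-yl)-4H-chromen-4-one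
Product: 18 Kanzonol L
Conditions: HCl (3 M in MeOH, catalytic to few equiv), MeOH–THF, 0 °C → rt, close monitoring
Reagents that add atoms: none
Why: Acid-catalysed transacetalization of the three MOM ethers to methanol, with dilute acid at low temperature chosen to spare the prenyl groups and the chromene.

**Compound list**

1 | 3-hydroxyphenyl benzoate | O=C(Oc1cccc(O)c1)c1ccccc1 | starting material
2 | 2-bromo-5-hydroxyphenyl benzoate | O=C(Oc1cc(O)ccc1Br)c1ccccc1 | intermediate
3 | 2-bromo-5-(methoxymethoxy)phenyl benzoate | COCOc1ccc(Br)c(OC(=O)c2ccccc2)c1 | intermediate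
4 | 2-bromo-5-(methoxymethoxy)phenol | COCOc1ccc(Br)c(O)c1 | intermediate
5 | 3-methylbut-2-enal (prenal) | CC(C)=CC=O | starting material
6 | 8-bromo-5-(methoxymethoxy)-4-(2-methylprop-1-en-1-yl)-2-phenyl-4H-1,3,2-benzodioxaborinine (racemic) | COCOc1ccc(Br)c2OB(c3ccccc3)OC(C=C(C)C)c12 | intermediate (not isolated)
7 | (Z)-6-bromo-3-(methoxymethoxy)-2-(3-methylbut-2-en-1-ylidene)cyclohexa-3,5-dien-1-one | O=C1C(Br)=CC=C(OCOC)/C1=C/C=C(C)C | intermediate (not isolated)
8 | 8-bromo-5-(methoxymethoxy)-2,2-dimethyl-2H-chromene | COCOc1ccc(Br)c2c1C=CC(C)(C)O2 | intermediate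
9 | 2-[5-(methoxymethoxy)-2,2-dimethyl-2H-chromen-8-yl]-4,4,5,5-tetramethyl-1,3,2-dioxaborolane | COCOc1ccc(B2OC(C)(C)C(C)(C)O2)c2c1C=CC(C)(C)O2 | intermediate
10 | 1-(2,4,6-trihydroxyphenyl)ethan-1-one | CC(=O)c1c(O)cc(O)cc1O | starting material
11 | 1-bromo-3-methylbut-2-ene | CC(C)=CCBr | starting material
12 | 1-[2,4,6-trihydroxy-3,5-bis(3-methylbut-2-en-1-yl)phenyl]ethan-1-one | CC(=O)c1c(O)c(CC=C(C)C)c(O)c(CC=C(C)C)c1O | intermediate
13 | 1-[2-hydroxy-4,6-bis(methoxymethoxy)-3,5-bis(3-methylbut-2-en-1-yl)phenyl]ethan-1-one | CC(=O)c1c(O)c(CC=C(C)C)c(OCOC)c(CC=C(C)C)c1OCOC | intermediate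
14 | (E)-3-(dimethylamino)-1-[2-hydroxy-4,6-bis(methoxymethoxy)-3,5-bis(3-methylbut-2-en-1-yl)phenyl]prop-2-en-1-one | CN(C)/C=C/C(=O)c1c(O)c(CC=C(C)C)c(OCOC)c(CC=C(C)C)c1OCOC | intermediate
15 | 2-(dimethylamino)-3-iodo-5,7-bis(methoxymethoxy)-6,8-bis(3-methylbut-2-en-1-yl)chroman-4-one (racemic, mixture of diastereomers) | COCOc1c(CC=C(C)C)c(OCOC)c2C(=O)C(I)C(N(C)C)Oc2c1CC=C(C)C | intermediate (not isolated)
16 | 3-iodo-5,7-bis(methoxymethoxy)-6,8-bis(3-methylbut-2-en-1-yl)-4H-chromen-4-one | COCOc1c(CC=C(C)C)c(OCOC)c2c(=O)c(I)coc2c1CC=C(C)C | intermediate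
17 | 5,7-bis(methoxymethoxy)-3-[5-(methoxymethoxy)-2,2-dimethyl-2H-chromen-8-yl]-6,8-bis(3-methylbut-2-en-1-yl)-4H-chromen-4-one | COCOc1c(CC=C(C)C)c(OCOC)c2c(=O)c(-c3ccc(OCOC)c4c3OC(C)(C)C=C4)coc2c1CC=C(C)C | intermediate
18 | Kanzonol L, 5,7-dihydroxy-3-(5-hydroxy-2,2-dimethyl-2H-chromen-8-yl)-6,8-bis(3-methylbut-2-en-1-yl)-4H-chromen-4-one | CC(C)=CCc1c(O)c(CC=C(C)C)c2occ(-c3ccc(O)c4c3OC(C)(C)C=C4)c(=O)c2c1O | target

**Totals**

Total step count: 11.
Longest linear sequence: 7 steps (steps 1, 2, 3, 4, 5, 10, 11); the ring A/C branch (steps 6 to 9) is 4 steps before the union.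

**Three steps most likely to fail**

Step 4. Boronate-templated attack at the ortho carbon flanked by two oxygens may be slow, and prolonged acid at reflux may strip the MOM acetal, which would open O4' to competing closure. Fallback: phenol 4 would be O-alkylated with 3-chloro-3-methylbut-1-yne (DBU, CuCl2 (catalytic), MeCN, 0 °C) to give 1-bromo-4-(methoxymethoxy)-2-[(2-methylbut-3-yn-2-yl)oxy]benzene F1. Heating F1 (N,N-diethylaniline, 180 °C) should trigger the aryl propargyl ether Claisen rearrangement ([3,3] shift to the only free ortho carbon, enolization, 1,5-hydrogen shift, oxa-6π closure). This fallback sets out from 4 and returns to the route at chromene 8.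

Step 9. Iodonium formation at the prenyl alkenes, with capture by the neighbouring phenol or MOM oxygen (iodoetherification), may compete with iodination of the enaminone, and the acid released may cleave MOM groups. Fallback: the iodochromone is bypassed. Ketone 13 would be α-arylated with bromochromene 8 (Pd2(dba)3, XPhos, NaOtBu (2.5 equiv), toluene, 80 °C; palladium-catalysed ketone α-arylation) to give 1-[2-hydroxy-4,6-bis(methoxymethoxy)-3,5-bis(3-methylbut-2-en-1-yl)phenyl]-2-[5-(methoxymethoxy)-2,2-dimethyl-2H-chromen-8-yl]ethan-1-one F2. Heating F2 with DMF dimethyl acetal (toluene, 100 °C) should give the enaminone at the benzylic carbon and close ring C with loss of dimethylamine. This fallback sets out from 13 and 8 and returns to the route at isoflavone 17; steps 5, 8 and 10 are then not needed.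

Step 11. During protic MOM solvolysis the prenyl groups may cyclize onto the freed 5- and 7-hydroxyls (chroman formation), and the electron-rich chromene alkene may be protonated and hydrated or oligomerized. Fallback: the MOM groups are exchanged instead of solvolysed. Compound 17 would be treated with TMSOTf and 2,2'-bipyridyl (MeCN, 0 °C → rt), which converts aryl MOM ethers into aryl trimethylsilyl ethers without free protic acid, to give 3-[2,2-dimethyl-5-(trimethylsilyloxy)-2H-chromen-8-yl]-6,8-bis(3-methylbut-2-en-1-yl)-5,7-bis(trimethylsilyloxy)-4H-chromen-4-one F3. F3 would then be desilylated with water (or K2CO3 (catalytic), MeOH, rt). This fallback sets out from 17 and returns to the route at target 18.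

**Further compounds**

F1 | step 4 | 1-bromo-4-(methoxymethoxy)-2-[(2-methylbut-3-yn-2-yl)oxy]benzene | COCOc1ccc(Br)c(OC(C)(C)C#C)c1
F2 | step 9 | 1-[2-hydroxy-4,6-bis(methoxymethoxy)-3,5-bis(3-methylbut-2-en-1-yl)phenyl]-2-[5-(methoxymethoxy)-2,2-dimethyl-2H-chromen-8-yl]ethan-1-one | COCOc1c(CC=C(C)C)c(O)c(C(=O)Cc2ccc(OCOC)c3c2OC(C)(C)C=C3)c(OCOC)c1CC=C(C)C
F3 | step 11 | 3-[2,2-dimethyl-5-(trimethylsilyloxy)-2H-chromen-8-yl]-6,8-bis(3-methylbut-2-en-1-yl)-5,7-bis(trimethylsilyloxy)-4H-chromen-4-one | C[Si](C)(C)Oc1c(CC=C(C)C)c(O[Si](C)(C)C)c2c(=O)c(-c3ccc(O[Si](C)(C)C)c4c3OC(C)(C)C=C4)coc2c1CC=C(C)C
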